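I counted what would be left.

A solid substrate dissolved into a stirred flask. A catalyst turned the dissolved starting material into target, with a partner fed at a steady rate.

solid substrate 0.25 M; partner 0.600 equiv (fed, over 50 min); free catalyst 0.12 mol%; time 40 h

    starting material + free catalyst → catalyst intermediate A (k1 = 140 /M/min)
    catalyst intermediate A ⇌ catalyst intermediate B (K2 = 1.4, k2 = 42 /min)
    partner + catalyst intermediate B → catalyst intermediate C (k3 = 3900 /M/min)
    catalyst intermediate C → free catalyst + target (k4 = 39 /min)
    solid substrate ⇌ starting material, rate k5*(cs5 - [starting material]) while solid is left; crystals form when [starting material] > cs5 (cs5 = 0.082 M, k5 = 0.012 /min)

- as a solid, counted per litre of solution: solid substrate
- at the start none of the solid substrate is in solution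
- what has only dissolved of solid substrate counts as not reacted
- the reaction counts as stopped when no species that holds the solid substrate changes by six tenths of a point or more over the second half of the time
- starting material means what is dissolved; the solid is not counted in it
- run time (flask): 40 h

1. at 40 h, what has stopped the reaction, if anything has (for what has run out or reacted, a solid counts together with what of it has only dissolved) (the partner has run out first / it is still moving / all of the solid substrate has reacted / no working catalyst is left / forward and back rates have come level)
2. part of the solid substrate that has turned into other species by 40 h (what has only dissolved does not count)
3. how much target there is at 40 h, in percent of the solid substrate charged
4. how much starting material there is at 40 h, in percent of the solid substrate charged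

I took the settings one by one, working with what stays unturned and not with what forms. First the partner. Each turn of the cycle takes one partner and one starting material, so the partner is the limiting reagent, and its 0.150 M makes at most 60.0% target. After that 0.150 M had reacted, I expected the catalyst to wait as intermediates A and B, each holding one substrate. That takes 3.000 × 10⁻⁴ M more. Subtracting both from the charge leaves 0.0997 M. I call this the remainder: the substrate per litre that neither target nor catalyst can take up.

The remainder is more than the solubility 0.082 M. So I expected [starting material] to stand at 32.8% of the charge, with 7.08% undissolved. More partner, with the solid held, shrinks the remainder, and I expected [starting material] to hold until the remainder reached the solubility. More solid, with equivalents held, makes the same solubility a smaller share of the charge, so that percentage falls.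

The catalyst's share is far less than the remainder, and it adds 0.12 mol% to the conversion, giving 60.1%. At its fastest, dissolution needs 3.93 h to supply the target and fill the solution. The feed of 50 min is shorter than that, and the run is longer. That figure is a lower bound, since dissolution slows near saturation, on a time scale of 1.39 h. The run is much longer than that scale too. Step 1 alone, with the catalyst as charged, halves starting material in 0.28 h, which is shorter than the run. So I expected neither feed time nor run time to matter.

The forecast agreed with me: the partner has run out first, conversion 60.12% (59.9% to 60.3%), target 60% (59.7% to 60.1%), starting material 32.8% (32.5% to 33%). Its ground for the last was that “solubility sets the starting material level”.

The flask's end at 40 h was this: the partner has run out first, conversion 60.1%, target 60.0%, starting material 32.8%, with 0% of the partner remaining. Beside that starting material stood 7.08% solid. Moved by a factor of 1.3, the settings of this flask shifted starting material at most thus: partner (11 points), then solid substrate (7.6 points), then free catalyst (under 0.05 points). The drawn-out feed changed conversion by nothing, nor did ten times the time. A neighbouring flask took 0.062 M of solid substrate, equivalents and loadings held. Its remainder is 0.0247 M, less than the solubility, so by hand no solid stays and starting material is 39.9%. That neighbour ended with 0% solid substrate and 39.9% starting material.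

The numbers of this flask are those of an exercise; the flask was simulated.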